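Divide the product at the last reading by the nucleophile charged and you have, as a reading with its scatter, the chance that one nucleophile molecule had ended as product by then, a selectivity: 0.375 in Thursday's run and 0.149 in Sunday's. Sunday's run still held 65.6% of its electrophile, so expect much of the nucleophile to go somewhere other than product.

the same everywhere: electrophile 20 mM

|  | nucleophile | buffer base | buffer acid | remark | time |
|---|---|---|---|---|---|
| Thursday's | 0.53 equiv | 3 equiv | 2 equiv | run made earlier |  |
| Sunday's | 2.1 equiv | 3 equiv | 2 equiv | run made earlier |  |
| Friday's | 1.05 equiv | 1.5 equiv | 2 equiv | run made earlier |  |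
| flask | 1.05 equiv | 3.00 equiv | 2.00 equiv |  | 2.5 h |

| run | time / h | electrophile / % | product / % |
|---|---|---|---|
| Thursday's | 0.333 | 92.4 | 7.1 |
| Thursday's | 0.833 | 86.9 | 10.6 |
| Thursday's | 1.50 | 82.8 | 15.2 |
| Thursday's | 2.50 | 81.9 | 19.9 |
| Sunday's | 0.333 | 82.4 | 16.9 |
| Sunday's | 0.833 | 74.3 | 23.2 |
| Sunday's | 1.50 | 71.0 | 27.3 |
| Sunday's | 2.50 | 65.6 | 31.2 |
| Friday's | 0.333 | 86.9 | 12.4 |
| Friday's | 0.833 | 81.4 | 17.7 |
| Friday's | 1.50 | 76.4 | 24.3 |
| Friday's | 2.50 | 76.3 | 23.5 |

(readings scatter by 1 percentage point)

- the earlier runs do not show the pH; that part of a forecast is a guess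

1. part of the electrophile that has reacted at 2.5 h
2. pH of the solution at 2.5 h

Reckon by the charge, then: between Thursday's run and Sunday's, with electrophile and buffer the same, each doubling of the nucleophile charge added on average 5.7 percentage points of product at the last reading; call this the doubling gain. This flask holds twice Thursday's charge, so when you come at 2.5 h, counting each product as one electrophile reacted, expect 25.5% of the electrophile reacted, with a scatter of 1 point on each reading behind that figure, and the rest of it still standing. Leave the buffer alone, and take any pH as a guess, since no run shows one.

The forecast reads 25% and pH 7, holding that “base has little effect”.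

The flask gives 25.5% reacted and pH 7.88, with less nucleophile left than electrophile, 3.2% against 75% of their charges. Put this result between the last product readings of the two runs: the doubling gain comes to 5.6 points from Thursday's reading up to it and 5.7 points from it up to Sunday's reading.

    electrophile + nucleophile → acid + product + leaving group (k = 0.00980 M⁻¹ s⁻¹)
    protonated nucleophile ⇌ nucleophile + acid, settled at all times (K = 1.30 × 10⁻⁵ M)
    2 nucleophile → homo dimer (k = 0.0340 M⁻¹ s⁻¹)
    buffer acid ⇌ buffer base + acid, settled at all times (K = 1.60 × 10⁻⁸ M)

Now read the same flask at 1.0 h: the doubling gain, read at the last readings and carried to earlier times as a rough estimate, added to Thursday's product readings on either side of that time gives 16.2% at 0.833 h and 20.8% at 1.50 h. The computed neighbour stands at 20.3% reacted, between the two.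

The earlier runs and the new flask were computed with made-up constants, and the scatter is random.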